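The meeting opened on slowness: in Friday's flask, as charged, E, the initiator, has a half-life of 0.76 s against Q, and X one of 2.5 s against J, the monomer, while the chains have 8.0 min to grow.

    J + E → D + G (k1 = 0.47 M⁻¹ s⁻¹)
    J + D → G + D, rate k2*[D]*[J] (k2 = 0.81 M⁻¹ s⁻¹)
    G + D → J + D, rate k3*[D] as long as [G] is above zero (k3 = 0.12 s⁻¹)
    X + J → X.J (k4 = 0.73 M⁻¹ s⁻¹)
    E + Q → E.Q (k5 = 110 M⁻¹ s⁻¹)

- Friday's: J 0.38 M; X 7.60 mM; E 9.5 mM; Q 8.3 mM; time 8.0 min
- Thursday's: J 0.38 M; X 5.00 mM; E 9.5 mM; Q 8.3 mM; time 8.0 min

* which of the two ends with the longer chains by the average number of monomer units in a chain (chains begun, living or dead) ("neither" if they lie within 10%) (Friday's / Thursday's / neither)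
* average number of monomer units in a chain (chains begun, living or dead) at the end, Friday's
* average number of monomer units in a chain (chains begun, living or dead) at the end, Thursday's

- the average divides the monomer in chains by the number of chains begun, living and dead together
- run time (Friday's): 8.0 min

The chair asked first how many chains there were. The analyst argued that Q and J compete for E, and she called a the level of Q at which the two take E equally fast: the constant of E with J times the charged J over the constant of E with Q, here 1.62 mM. Integrated, the chains begun are a times ln(Q charged / Q left). Putting Q left near a, she got D, the living ends, at 2.65 mM; the balance of E then leaves 1.45 mM of Q, close enough inside a logarithm.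

The process chemist replied that J does not simply drain away. With D steady, it relaxes towards a floor, the return constant over the growth constant, 0.148 M. Its excess above that floor shrinks as exp(−θ), where θ is the reaction clock, the growth constant times D times the time: 1.03.

The chair wanted the curve replaced by its mean. The length is the growth constant times the time times the mean excess, and an exponential's mean is (1 − exp(−θ))/θ of its start, 0.624. Subtracting X's charge from J, the starting excess is 0.224 M on Friday's and 0.227 M on Thursday's. The meeting minuted 54.4 units for Friday's and 55.1 for Thursday's, a gap inside 10%.

The forecast said neither, with 54 and 54.5: “X only removes a few mM of monomer and does not touch the living ends”.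

The simulation gives neither, with 54.0 for Friday's and 54.6 for Thursday's.

In Friday's, the clock at 1.03 puts J at 60.1% of its charge, and the flask holds 59.3%. Now take the neighbour of Friday's charged with 0.0021 M of Q. Its Q falls to 0.893% of that charge, so the chains are about E minus Q, 7.40 mM, and the flask reads 0.00742 M. The clock of that neighbour reaches 2.88, further than the 1.03 of Friday's, and the reckoned length is 28.6. That neighbour ends with 55.7% of the charged J in G, the monomer in chains, and 28.5 units a chain, fewer than the 54.0 of Friday's.

The constants used here are made up; the flask was simulated.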